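We look for the slowness of this flask in the carrier loop, where spent carrier is recharged from the salt in the second phase and fresh carrier hands over to the starting material.

    starting material ⇌ dormant form (K1 = 2.0, k1 = 0.0157 min⁻¹)
    spent carrier + salt in the second phase ⇌ fresh carrier + spent salt in the second phase (K2 = 0.363, k2 = 0.467 L mol⁻¹ min⁻¹)
    starting material + fresh carrier → product + spent carrier (k3 = 0.638 L mol⁻¹ min⁻¹)
    starting material + protic impurity → quenched substrate (k4 = 0.0499 L mol⁻¹ min⁻¹)

common to all: starting material 0.30 M; salt in the second phase 0.300 M; protic impurity 0.150 M; time 2.0 h; volume of the second phase over the first 0.25
- Monday's: spent carrier 30 mM
- Thursday's: spent carrier 60 mM

- in the second phase: salt in the second phase, spent salt in the second phase; everything else is in the first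
- charges count per volume of the first phase; a concentration in a rate is the amount of a species over the volume of its own phase; every rate counts per litre of the first phase
- run time (Monday's): 2.0 h

* which of these there is most of at the end, counted by the starting material in it, Monday's (product / starting material)
* which of these there is most of at the end, counted by the starting material in it, Thursday's (product / starting material)
* final amount of the leader among these, as a percentage of the starting material charged, in Monday's
* final amount of the leader among these, as a percentage of the starting material charged, in Thursday's

**Two clocks.** At the charged concentrations the forward exchange has a half-life of 1.2 min on Monday's, and step 3 gives fresh carrier one of 3.62 min. Both are short against 2.0 h, and the exchange is the faster, so we take the exchange as near its balance and reckon with amounts.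

**Two amounts.** Each fresh carrier made leaves one spent salt, and each product turns one fresh carrier back to spent, so spent salt equals product plus fresh carrier. Salt and spent salt share a phase, so the volume ratio cancels at balance. Fresh and spent carrier stand equal once spent salt reaches 79.9 mM per litre of the first phase. Subtracting the fresh carrier then standing, 15.0 mM on Monday's, gives the even-share product, the product present when fresh and spent carrier are equal: 64.9 mM. Thursday's, with 30.0 mM standing, has 49.9 mM. Against the charge of 0.30 M these are 21.6% and 16.6%. Beyond them most of the carrier is spent. Our reckoning stops there and gives no final yield.

**The forecast.** It names product as leader on Monday's at 36% and product on Thursday's at 50%, holding that “turnover slows as spent salt builds up and drives the exchange back”.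

**The flask.** Monday's ends with 34.4% product against 11.8% starting material, Thursday's with 46.0% against 8.57%. The forecast stands within its margin.

**Heavier charge.** After 1.00 h Monday's reads 27.5% product, past its even share, with fresh carrier at 42.0% and spent carrier, the resting state, at 58.0%. The neighbour charged with 1.2 M starting material keeps Monday's salt and carrier, but at that charge step 3 gives fresh carrier a half-life of 0.905 min, shorter than the exchange's 1.2 min, so at its start we cannot take the exchange as near its balance, and we reckon no even-share product for it. It ends with 229 mM product, above Monday's even-share product of 64.9 mM, and with fresh carrier at 8.61%. There the leader changes: starting material holds 23.8% against 19.1% product.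

The numbers of this flask belong to no real substance; the run is a simulation.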